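## Analysis of the target

Target 33 is a linear sesquineolignan. Three catechol-derived arenes are joined by two 2-aryl-3-(hydroxymethyl)-2,3-dihydro-1,4-benzodioxine units: ring A carries the (E)-3-hydroxyprop-1-enyl chain, ring B sits in the middle, and ring C is a free catechol. The inner dioxane holds C7 and C8 with its oxygen atoms on ring A; the outer dioxane holds C7' and C8' with its oxygen atoms on ring B. Both dioxanes are trans but of opposite absolute sense, (7S,8S) inside and (7'R,8'R) outside. The two pairs are separated by ring B, so each pair needs its own source of absolute control, while within a pair one centre can steer the other. On rings A and B the regiochemistry is the same: the oxygen bearing the benzylic carbon (C7 or C7') is meta to the carbon substituent of the ring, and the oxygen bearing C8 or C8' is para. The free catechol oxidises in air under base, the p-alkoxycinnamyl alcohol ionises in acid, and the benzylic aryl ether bonds at C7 and C7' are each para to an oxygen donor, so strong acid, hydrogenolysis and benzylic oxidants must be kept out of the late steps. The difficulty is to build two unsymmetrical catechol diethers with full regiocontrol and two trans stereo pairs of opposite configuration. The strategy rests on C8': its hydroxymethyl carbon C9' is read as a vinyl group C9'=C10' shortened by one carbon, which makes C8' the inner terminus of an allyl unit C8'–C9'–C10' next to C7', whose aryl ether bond to the ring B oxygen meta to C7 is already in place.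

## Retrosynthetic reasoning

**Silyl ethers and side chain.** Target 33 is traced back to its tetrasilyl ether 32 and this to the ethyl cinnamate 31 (four O–Si bonds; oxidation level of the ring A side chain). Silyl groups leave under buffered, non-acidic, non-reductive conditions that the catechol, the cinnamyl alcohol and the benzylic ethers tolerate. Carrying the side chain as an unsaturated ester from the start means ring A needs no late C–C bond.

**Inner dioxane, O–aryl bond.** In 31 the bond between the C7 oxygen and ring A is cut, giving bromo alcohol 30. Closing on the arene side leaves both sp3 centres untouched, so the ring inherits the configuration of the open chain, and the bromine atom marks the ring A carbon meta to the side chain. The forward coupling proceeds with retention, so a trans ring requires the threo (7S,8S) arrangement in 30. The primary hydroxyl of diol 29 could close a six-membered ring equally well, so it is blocked first (29 to 30) with a silyl group too bulky to migrate to the neighbouring alkoxide.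

**Inner stereo pair, C7–C8 bond.** Diol 29 comes from imide 28 by reductive removal of the auxiliary. Imide 28 is cut between C7 and C8 into aldehyde 18 and aryloxyacetyl imide 26. A syn-selective auxiliary aldol makes the threo pair in one step under control of oxazolidinone 22 alone, which matters because the outer centres are remote and of opposite sense. Imide 26 is assembled from phenol 21 (from aldehyde 19 and ylide 20) and chloroacetyl imide 25 (from 22 and 23); this fixes the future O–C8 oxygen para to the side chain.

**Aldehyde 18 back to the vinyl dioxane.** Aldehyde 18 is the hydrolysis product of acetal 17, the silyl ether of alcohol 16. Alcohol 16 arises from vinyl compound 14 by oxidative cleavage of C9'=C10' with reductive work-up through aldehyde 15. The acetal protects the ring B carbonyl group from the hydride work-up. One carbon is given up, and in return C8' becomes reachable by allyl chemistry.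

**Outer dioxane, O–C8' bond (key disconnection).** In 14 the bond from the ring B oxygen para to the acetal to C8' is cut. This leads to phenol 13, in which C8' is the inner end of an (E)-allylic carbonate and C7' already carries its aryl ether. Cutting here lets C7' control C8' in a six-membered closure, the competing ring size is eight, and the regiochemistry on ring B is decided by which oxygen is free. The forward step must ionise the carbonate selectively and deliver the trans ring.

**Allylic carbonate, C9'=C10' bond.** Compound 13 is cut at its double bond into vinyl ether 11 and allyl methyl carbonate 12 (cross-metathesis). Reducing a C8'≡C9' triple bond to the (E)-alkene by hydroalumination was set aside. The directing C10' alkoxide would place aluminium on C8', β to the benzylic aryloxy group at C7', an arrangement set up for elimination of the aryloxide and loss of the C7' ether. Metathesis brings in C10' and the leaving group together under neutral conditions and favours the (E)-alkene.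

**Vinyl group and free phenol.** Compound 11 is the semihydrogenation product of alkyne 10, and 10 is the de-allylated form of 9. The allyl ether on the para oxygen of ring B is removed at the alkyne stage because 9 is the last intermediate without a second group that a palladium allyl-transfer catalyst would ionise.

**C7'–O bond.** Compound 9 is cut between C7' and the ring B oxygen meta to the acetal, giving (R)-propargylic alcohol 6 and phenol 8. The forward reaction is a Mitsunobu displacement with inversion. A propargylic alcohol is used so that SN2' substitution does not intervene, and the mono-allyl ether 8 ensures that only the meta oxygen can react.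

**Building blocks.** Alcohol 6 comes from its C-silyl precursor 5, formed by catalytic asymmetric addition of alkyne 3 (as zinc acetylide 4) to aldehyde 2, the bis-silyl ether of 1. Phenol 8 is the acetal of 7, made from the same aldehyde 1 by alkylation of its more acidic para hydroxyl group.

## Alternatives that were turned down

**Alternative 1:** The outer dioxane is cut at O–C7' instead of O–C8'. The precursor is catechol mono-ether A2, whose C7' is still a methylene group attached to a 4-hydroxyphenyl ring C. A mild two-electron oxidant raises this 4-hydroxybenzyl unit to the quinone methide level, and the free ring B phenol adds 6-exo to C7' to give the trans benzoate A1.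
- For: C8' can come from the chiral pool, the closure is short and needs no transition-metal catalyst, and trans is the expected preference.
- Against: only the 1,2-relationship to C8' controls C7', in a fast addition to a planar, very reactive electrophile, and a cis isomer cannot be corrected without acid. The oxidant must distinguish the ring C phenol from the free, electron-rich ring B phenol in the same molecule. Ring C needs differentiated oxygens with an acetal mask, whose acidic removal at the end endangers the cinnamyl alcohol and the benzylic ethers. The benzoate needs a redox adjustment before the inner ring can be built.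
- Comparison: on step count to the outer ring this alternative is as strong or stronger. The chosen strategy offers two control elements for C8' (substrate chair and matched ligand, in a reversible closure) and one fluoride-labile protecting scheme throughout.

**Alternative 2:** The inner dioxane is cut at the bond from the para oxygen to C8, with ring A present as methyl shikimate. The precursor is hydroxy ketone A4, a 5-O-alkylated methyl shikimate. A hydrosilane with a silyl triflate Lewis acid reduces its hemiketal through the cyclic cation to the trans-fused dioxane A3, forming the bond from shikimate O4 to C8 and the C8–H bond.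
- For: absolute configuration comes from the chiral pool without an auxiliary, axial hydride delivery to a six-membered cyclic cation is dependable, and the two ring A oxygens cannot be confused.
- Against: C7 in A4 is benzylic and α to the ketone, so it can epimerise. The strong Lewis acid acts on a molecule that already holds the acid-labile C7' ether and several silyl ethers. After closure, A3 must be dehydrated and dehydrogenated to an arene in the presence of electron-rich benzylic ethers, and the ester must be extended by two carbons. The shikimate centres are used only as a relay and then destroyed.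
- Comparison: the alternative is stronger on regiochemical certainty of ring A and needs no stoichiometric auxiliary. The chosen strategy offers an aromatic ring A with its side chain in place from the first step, a ring closure under basic, non-ionising conditions, and a shorter endgame.

**Alternative 3:** The inner dioxane is cut at O–C7 by a conjugate addition. The precursor is α-aryloxy enal A6 with a free ring A phenol. A chiral primary amine salt forms the iminium ion, the phenol adds 6-endo to C7, and C8 settles trans by enolisation, giving aldehyde A5 with a ring A bromide.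
- For: it is catalytic, sets C7 directly, lets C8 correct itself, and is shorter for the inner ring than an auxiliary aldol sequence.
- Against: the acceptor is deactivated twice, by the para-alkoxy donor of ring B on the β-carbon and by the α-aryloxy branch, which also hinders the iminium ion. Phenol conjugate additions are reversible, so A5 can reopen by β-elimination of the phenoxide that added, and C7 erodes. A5 is an α-aryloxy aldehyde that must be reduced at once. The bromide still requires a late C–C coupling to install the side chain.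
- Comparison: on step count and atom economy for the inner ring the alternative is stronger. The chosen strategy offers an irreversible C–C bond formation that fixes C7 and C8 together and a closure with retention. Its risk sits in the outer-ring palladium step, which is itself reversible towards the trans isomer.

Key step: step 10

Assumption: catalyst-bound species that exist only within one operation (π-allyl-, aryl- and alkylidene-metal complexes, Mitsunobu phosphonium adducts) are described in the Why lines and are not numbered.

Abbreviations in names: TBS = tert-butyldimethylsilyl; TIPS = triisopropylsilyl; ArC = 3,4-bis(TBS-oxy)phenyl (ring C); BD = (2R,3R)-3-ArC-2-[(TBS-oxy)methyl]-2,3-dihydro-1,4-benzodioxin-6-yl (rings B and C with the outer dioxane, as in 18).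

## Route

Step 1
Reactants: 1 3,4-dihydroxybenzaldehyde
Product: 2 3,4-bis(TBS-oxy)benzaldehyde
Conditions: TBSCl (2.4 equiv), imidazole (5 equiv), DMF, 0 °C → rt
Reagents that add atoms: tert-butyldimethylsilyl chloride, CC(C)(C)[Si](C)(C)Cl
Why: Imidazole-promoted silylation of both phenols; the aldehyde is untouched and the bis-silyl catechol tolerates the neutral and mildly basic steps that follow.

Step 2
Reactants: 2 3,4-bis(TBS-oxy)benzaldehyde; 3 ethynyltrimethylsilane
Product: 5 (S)-1-ArC-3-(trimethylsilyl)prop-2-yn-1-ol, via methylzinc trimethylsilylacetylide 4 (not isolated)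
Conditions: 3 (3 equiv), Me2Zn (3 equiv), (R,R)-ProPhenol (10 mol%), Ph3PO (20 mol%), toluene, 4 °C
Reagents that add atoms: none
Why: Catalytic asymmetric alkynylation of an aryl aldehyde by a dinuclear zinc–ProPhenol complex; the alkynyl group must add to the Re face of 2 (descriptor S only because the silylalkynyl group outranks the aryl group), and the ligand antipode that does so is used, (R,R) being expected by analogy with its alkynylations of other aldehydes. A ketone reduction was not chosen because a carbonyl carbon flanked by an aryl and an alkynyl group offers the usual transfer-hydrogenation catalysts two competing π substituents.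

Step 3
Reactants: 5 (S)-1-ArC-3-(trimethylsilyl)prop-2-yn-1-ol
Product: 6 (R)-1-ArC-prop-2-yn-1-ol
Conditions: AgNO3 (10 mol%), acetone/H2O (4:1), rt, dark
Reagents that add atoms: none
Why: Silver-catalysed protodesilylation of the alkynylsilane through a silver acetylide under neutral conditions, which spares the base-labile aryl silyl ethers; the carbinol centre is not involved (descriptor R by priority change only).

Step 4
Reactants: 1 3,4-dihydroxybenzaldehyde
Product: 7 4-(allyloxy)-3-hydroxybenzaldehyde
Conditions: allyl bromide (1.05 equiv), NaHCO3 (1.2 equiv), NaI (cat.), DMF, 40 °C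
Reagents that add atoms: allyl bromide, C=CCBr
Why: Regioselective Williamson mono-alkylation; with a weak base only the more acidic 4-hydroxyl, para to the formyl group, is deprotonated and alkylated.

Step 5
Reactants: 7 4-(allyloxy)-3-hydroxybenzaldehyde
Product: 8 2-(allyloxy)-5-(dimethoxymethyl)phenol
Conditions: HC(OMe)3, MeOH, PPTS (cat.), rt; Et3N quench
Reagents that add atoms: trimethyl orthoformate, COC(OC)OC; methanol, CO
Why: Acid-catalysed acetalisation driven by the orthoester as water scavenger; the acetal protects the ring B carbonyl group from the hydride work-up of step 11.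

Step 6
Reactants: 6 (R)-1-ArC-prop-2-yn-1-ol; 8 2-(allyloxy)-5-(dimethoxymethyl)phenol
Product: 9 1-(allyloxy)-2-{[(1S)-1-ArC-prop-2-yn-1-yl]oxy}-4-(dimethoxymethyl)benzene
Conditions: PPh3 (1.3 equiv), DIAD (1.3 equiv), toluene, −20 → 0 °C
Reagents that add atoms: none
Why: Mitsunobu etherification; the phenol of 8, meta to the acetal, displaces the oxyphosphonium of 6 with inversion to give the (S) aryl ether. A propargylic alcohol has little tendency to SN2' substitution, and the non-polar solvent and low temperature hold back ionisation of the electron-rich benzylic centre.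

Step 7
Reactants: 9 1-(allyloxy)-2-{[(1S)-1-ArC-prop-2-yn-1-yl]oxy}-4-(dimethoxymethyl)benzene
Product: 10 2-{[(1S)-1-ArC-prop-2-yn-1-yl]oxy}-4-(dimethoxymethyl)phenol
Conditions: Pd(PPh3)4 (5 mol%), morpholine (5 equiv), THF, rt
Reagents that add atoms: none
Why: De-allylation of the aryl allyl ether by zerovalent palladium with morpholine as allyl scavenger (Tsuji–Trost allyl transfer); it is placed here because the propargylic aryl ether is not ionised under these conditions, whereas every later intermediate up to 14 carries an allylic ether or carbonate.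

Step 8
Reactants: 10 2-{[(1S)-1-ArC-prop-2-yn-1-yl]oxy}-4-(dimethoxymethyl)phenol
Product: 11 2-{[(1S)-1-ArC-prop-2-en-1-yl]oxy}-4-(dimethoxymethyl)phenol
Conditions: H2 (1 atm), Pd/CaCO3 poisoned with Pb(OAc)2 (Lindlar catalyst), quinoline, EtOAc, rt
Reagents that add atoms: none
Why: Lindlar semihydrogenation of the terminal alkyne to the vinyl group; the poisoned catalyst should stop at the alkene and leave the benzylic C–O bond intact.

Step 9
Reactants: 11 2-{[(1S)-1-ArC-prop-2-en-1-yl]oxy}-4-(dimethoxymethyl)phenol; 12 allyl methyl carbonate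
Product: 13 (2E,4S)-4-ArC-4-[5-(dimethoxymethyl)-2-hydroxyphenoxy]but-2-en-1-yl methyl carbonate
Conditions: 12 (5 equiv), RuCl2(H2IMes)(=CH-C6H4-2-O-i-Pr) (second-generation Hoveyda–Grubbs catalyst, 5 mol%), CH2Cl2, 40 °C
Reagents that add atoms: none
Why: Olefin cross-metathesis between the hindered terminal alkene of 11, which should not homodimerise, and an excess of the unhindered allyl carbonate; the (E)-alkene is the thermodynamic product, and neither the stereocentre nor the free phenol takes part.

Step 10
Reactants: 13 (2E,4S)-4-ArC-4-[5-(dimethoxymethyl)-2-hydroxyphenoxy]but-2-en-1-yl methyl carbonate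
Product: 14 (2R,3R)-3-ArC-6-(dimethoxymethyl)-2-vinyl-2,3-dihydro-1,4-benzodioxine
Conditions: Pd2(dba)3·CHCl3 (2.5 mol%), DACH-phenyl Trost ligand (7.5 mol%, matched antipode), CH2Cl2 (0.02 M), rt
Reagents that add atoms: none
Why: Zerovalent palladium, formed from Pd2(dba)3·CHCl3 and the diphosphine, ionises the primary allylic methyl carbonate with loss of CO2 and methoxide, which deprotonates the ring B phenol, and gives a syn π-allyl complex over C8'–C9'–C10'. The closest known reaction type is the intramolecular Tsuji–Trost O-allylation of phenols that closes 2-vinyl-1,4-benzodioxanes and 2-vinylchromans. The phenoxide para to the acetal attacks the inner terminus C8' anti to palladium in a 6-exo closure that forms the O–C8' bond and the outer dioxane; attack at C10' would give an eight-membered ring and should not compete. The new centre C8' is controlled by C7': in the half-chair transition state the C7' aryl group and the allyl–palladium unit both lie pseudo-equatorial, which leads to the trans (7'R,8'R) ring, and the matched antipode of the ligand adds to this preference. The two diastereomeric π-allyl complexes exchange faces by π–σ–π slippage through the unsubstituted C10' terminus, so both can drain through the lower, trans transition state. The step needs trans over cis, 6-exo over 8-endo and ionisation of the carbonate only; the last is secured because a primary carbonate leaves far faster than the aryloxide at C7', which is no longer allylic after closure. Regiochemistry on ring B needs no control, since the meta oxygen already carries C7' and only the para phenol is free. Because the product is itself an allylic aryl ether at C8', the closure is reversible, and a cis isomer can return to the π-allyl complex and settle as the more stable trans ring.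

Step 11
Reactants: 14 (2R,3R)-3-ArC-6-(dimethoxymethyl)-2-vinyl-2,3-dihydro-1,4-benzodioxine
Product: 16 [(2R,3R)-3-ArC-6-(dimethoxymethyl)-2,3-dihydro-1,4-benzodioxin-2-yl]methanol, via benzodioxine-2-carbaldehyde 15 (not isolated)
Conditions: O3, CH2Cl2/MeOH (4:1), NaHCO3, Sudan Red 7B, −78 °C; then NaBH4, −78 → 0 °C
Reagents that add atoms: ozone, [O-][O+]=O
Why: Ozonolysis of the terminal alkene, which reacts much faster than the arenes (dye end-point), with borohydride work-up in the same flask; reduction at low temperature should precede epimerisation or β-aryloxide loss at the α-aryloxy aldehyde 15, so C8' keeps its configuration.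

Step 12
Reactants: 16 [(2R,3R)-3-ArC-6-(dimethoxymethyl)-2,3-dihydro-1,4-benzodioxin-2-yl]methanol
Product: 17 tert-butyl{[(2R,3R)-3-ArC-6-(dimethoxymethyl)-2,3-dihydro-1,4-benzodioxin-2-yl]methoxy}dimethylsilane
Conditions: TBSCl (1.3 equiv), imidazole (2.5 equiv), DMF, rt
Reagents that add atoms: tert-butyldimethylsilyl chloride, CC(C)(C)[Si](C)(C)Cl
Why: Standard silylation of the primary alcohol, needed because a free hydroxyl would consume the boron triflate of the aldol step; the basic conditions keep the acetal intact.

Step 13
Reactants: 17 tert-butyl{[(2R,3R)-3-ArC-6-(dimethoxymethyl)-2,3-dihydro-1,4-benzodioxin-2-yl]methoxy}dimethylsilane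
Product: 18 (2R,3R)-3-ArC-2-[(TBS-oxy)methyl]-2,3-dihydro-1,4-benzodioxine-6-carbaldehyde (BD–CHO)
Conditions: PPTS (10 mol%), acetone/H2O (10:1), rt
Reagents that add atoms: water, O
Why: Mild acid hydrolysis of the dimethyl acetal of an electron-rich benzaldehyde, fast enough under pyridinium tosylate that the silyl ethers and the benzylic ether at C7' should be unaffected.

Step 14
Reactants: 19 3-bromo-4-hydroxybenzaldehyde; 20 ethyl (triphenylphosphoranylidene)acetate
Product: 21 ethyl (E)-3-(3-bromo-4-hydroxyphenyl)prop-2-enoate
Conditions: 20 (1.3 equiv), toluene, 90 °C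
Reagents that add atoms: none
Why: Wittig olefination with a stabilised ylide, (E)-selective and tolerant of the free phenol; it places the complete side-chain carbon skeleton on ring A at the outset.

Step 15
Reactants: 22 (R)-4-benzyloxazolidin-2-one; 23 chloroacetyl chloride
Product: 25 (R)-4-benzyl-3-(chloroacetyl)oxazolidin-2-one, via lithium oxazolidinide 24 (not isolated)
Conditions: n-BuLi (1.0 equiv), THF, −78 °C; then 23 (1.1 equiv), −78 → 0 °C
Reagents that add atoms: none
Why: N-acylation of the lithiated auxiliary by the acid chloride, which reacts at the acyl carbon far faster than at the alkyl chloride.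

Step 16
Reactants: 21 ethyl (E)-3-(3-bromo-4-hydroxyphenyl)prop-2-enoate; 25 (R)-4-benzyl-3-(chloroacetyl)oxazolidin-2-one
Product: 26 ethyl (E)-3-(4-{2-[(4R)-4-benzyl-2-oxooxazolidin-3-yl]-2-oxoethoxy}-3-bromophenyl)prop-2-enoate
Conditions: K2CO3 (1.5 equiv), NaI (10 mol%), MeCN, 50 °C
Reagents that add atoms: none
Why: Williamson alkylation of the phenoxide by the activated α-chloro imide with iodide catalysis; the oxygen para to the acrylate thereby becomes the future O–C8 oxygen.

Step 17
Reactants: 26 ethyl (E)-3-(4-{2-[(4R)-4-benzyl-2-oxooxazolidin-3-yl]-2-oxoethoxy}-3-bromophenyl)prop-2-enoate; 18 BD–CHO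
Product: 28 (4R)-4-benzyl-3-[(2R,3S)-3-(BD)-2-{2-bromo-4-[(E)-3-ethoxy-3-oxoprop-1-en-1-yl]phenoxy}-3-hydroxypropanoyl]oxazolidin-2-one, via dibutylboron Z-enolate 27 (not isolated)
Conditions: 26 (1.2 equiv), Bu2BOTf (1.3 equiv), i-Pr2NEt (1.5 equiv), CH2Cl2, −78 → 0 °C; then 18, −78 → 0 °C; pH 7 phosphate buffer, MeOH, H2O2, 0 °C
Reagents that add atoms: none
Why: Evans syn aldol reaction; the (Z)-boron enolate of the aryloxyacetyl imide reacts through a closed chair transition state in which the benzyl group of the (R)-auxiliary shields one enolate face. This sets C8 and C7 together as the syn (threo) pair that becomes (7S,8S), independently of the remote outer dioxane.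

Step 18
Reactants: 28 aldol adduct
Product: 29 ethyl (E)-3-(3-bromo-4-{[(1S,2S)-1-(BD)-1,3-dihydroxypropan-2-yl]oxy}phenyl)prop-2-enoate
Conditions: LiBH4 (1.5 equiv), MeOH (1.5 equiv), THF, 0 °C
Reagents that add atoms: none
Why: Reductive cleavage of the N-acyl oxazolidinone, whose exocyclic carbonyl is much more electrophilic than the conjugated ethyl ester, so the cinnamate should survive at 0 °C and auxiliary 22 is recovered; no stereocentre is touched.

Step 19
Reactants: 29 threo diol
Product: 30 ethyl (E)-3-(3-bromo-4-{[(1S,2S)-1-(BD)-1-hydroxy-3-(TIPS-oxy)propan-2-yl]oxy}phenyl)prop-2-enoate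
Conditions: TIPSCl (1.2 equiv), imidazole (2.5 equiv), DMF, 0 °C → rt
Reagents that add atoms: triisopropylsilyl chloride, CC(C)[Si](Cl)(C(C)C)C(C)C
Why: Selective silylation of the primary alcohol by a bulky silyl chloride, leaving the benzylic secondary alcohol free; triisopropylsilyl is chosen because it resists 1,3-migration to the neighbouring alkoxide, which would expose the primary oxygen to the next ring closure.

Step 20
Reactants: 30 bromo alcohol
Product: 31 ethyl (E)-3-[(2S,3S)-3-(BD)-2-[(TIPS-oxy)methyl]-2,3-dihydro-1,4-benzodioxin-6-yl]prop-2-enoate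
Conditions: Pd(OAc)2 (5 mol%), rac-2-(di-tert-butylphosphino)-1,1'-binaphthyl (6 mol%), K3PO4 (1.5 equiv), toluene, 80 °C
Reagents that add atoms: none
Why: Palladium-catalysed intramolecular C–O coupling of a secondary alcohol with an ortho-bromoaryl ether (Buchwald–Hartwig etherification); oxidative addition, alkoxide exchange and reductive elimination from a six-membered palladacycle form the O–aryl bond. C7 keeps its configuration, so the threo precursor gives the trans (7S,8S) inner dioxane, and the bulky electron-rich phosphine favours reductive elimination over β-hydride loss.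

Step 21
Reactants: 31 bis-dioxane ethyl ester
Product: 32 (E)-3-[(2S,3S)-3-(BD)-2-[(TIPS-oxy)methyl]-2,3-dihydro-1,4-benzodioxin-6-yl]prop-2-en-1-ol
Conditions: i-Bu2AlH (2.5 equiv), CH2Cl2, −78 °C; aqueous potassium sodium tartrate
Reagents that add atoms: none
Why: 1,2-Reduction of the α,β-unsaturated ester to the (E)-allylic alcohol by the aluminium hydride at low temperature; silyl ethers and aryl ethers are inert.

Step 22
Reactants: 32 tetrasilyl ether
Product: 33 (E)-3-[(2S,3S)-3-[(2R,3R)-3-(3,4-dihydroxyphenyl)-2-(hydroxymethyl)-2,3-dihydro-1,4-benzodioxin-6-yl]-2-(hydroxymethyl)-2,3-dihydro-1,4-benzodioxin-6-yl]prop-2-en-1-ol (target, 7S,8S,7'R,8'R)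
Conditions: Bu4NF (8 equiv), AcOH (8 equiv), THF, 0 °C → rt, argon
Reagents that add atoms: none
Why: Fluoride cleavage of the two aryl and two alkyl silyl ethers; buffering with acetic acid keeps the liberated catechol protonated and away from air oxidation, and avoids the acid that would ionise the cinnamyl alcohol.

## Compound list

1 | 3,4-dihydroxybenzaldehyde | O=Cc1ccc(O)c(O)c1 | starting material
2 | 3,4-bis(TBS-oxy)benzaldehyde | O=Cc1ccc(O[Si](C)(C)C(C)(C)C)c(O[Si](C)(C)C(C)(C)C)c1 | intermediate
3 | ethynyltrimethylsilane | C#C[Si](C)(C)C | starting material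
4 | methylzinc trimethylsilylacetylide | C[Zn]C#C[Si](C)(C)C | intermediate (not isolated)
5 | (S)-1-ArC-3-(trimethylsilyl)prop-2-yn-1-ol | O[C@@H](c1ccc(O[Si](C)(C)C(C)(C)C)c(O[Si](C)(C)C(C)(C)C)c1)C#C[Si](C)(C)C | intermediate
6 | (R)-1-ArC-prop-2-yn-1-ol | O[C@@H](c1ccc(O[Si](C)(C)C(C)(C)C)c(O[Si](C)(C)C(C)(C)C)c1)C#C | intermediate
7 | 4-(allyloxy)-3-hydroxybenzaldehyde | O=Cc1ccc(OCC=C)c(O)c1 | intermediate
8 | 2-(allyloxy)-5-(dimethoxymethyl)phenol | COC(OC)c1ccc(OCC=C)c(O)c1 | intermediate
9 | 1-(allyloxy)-2-{[(1S)-1-ArC-prop-2-yn-1-yl]oxy}-4-(dimethoxymethyl)benzene | COC(OC)c1ccc(OCC=C)c(O[C@H](c2ccc(O[Si](C)(C)C(C)(C)C)c(O[Si](C)(C)C(C)(C)C)c2)C#C)c1 | intermediate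
10 | 2-{[(1S)-1-ArC-prop-2-yn-1-yl]oxy}-4-(dimethoxymethyl)phenol | COC(OC)c1ccc(O)c(O[C@H](c2ccc(O[Si](C)(C)C(C)(C)C)c(O[Si](C)(C)C(C)(C)C)c2)C#C)c1 | intermediate
11 | 2-{[(1S)-1-ArC-prop-2-en-1-yl]oxy}-4-(dimethoxymethyl)phenol | COC(OC)c1ccc(O)c(O[C@H](c2ccc(O[Si](C)(C)C(C)(C)C)c(O[Si](C)(C)C(C)(C)C)c2)C=C)c1 | intermediate
12 | allyl methyl carbonate | C=CCOC(=O)OC | starting material
13 | (2E,4S)-4-ArC-4-[5-(dimethoxymethyl)-2-hydroxyphenoxy]but-2-en-1-yl methyl carbonate | COC(OC)c1ccc(O)c(O[C@H](c2ccc(O[Si](C)(C)C(C)(C)C)c(O[Si](C)(C)C(C)(C)C)c2)/C=C/COC(=O)OC)c1 | intermediate (precursor of the key step)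
14 | (2R,3R)-3-ArC-6-(dimethoxymethyl)-2-vinyl-2,3-dihydro-1,4-benzodioxine | COC(OC)c1ccc2c(c1)O[C@H](c1ccc(O[Si](C)(C)C(C)(C)C)c(O[Si](C)(C)C(C)(C)C)c1)[C@@H](C=C)O2 | intermediate (product of the key step)
15 | (2S,3R)-3-ArC-6-(dimethoxymethyl)-2,3-dihydro-1,4-benzodioxine-2-carbaldehyde (trans; descriptor changed by priority only) | COC(OC)c1ccc2c(c1)O[C@H](c1ccc(O[Si](C)(C)C(C)(C)C)c(O[Si](C)(C)C(C)(C)C)c1)[C@@H](C=O)O2 | intermediate (not isolated)
16 | [(2R,3R)-3-ArC-6-(dimethoxymethyl)-2,3-dihydro-1,4-benzodioxin-2-yl]methanol | COC(OC)c1ccc2c(c1)O[C@H](c1ccc(O[Si](C)(C)C(C)(C)C)c(O[Si](C)(C)C(C)(C)C)c1)[C@@H](CO)O2 | intermediate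
17 | tert-butyl{[(2R,3R)-3-ArC-6-(dimethoxymethyl)-2,3-dihydro-1,4-benzodioxin-2-yl]methoxy}dimethylsilane | COC(OC)c1ccc2c(c1)O[C@H](c1ccc(O[Si](C)(C)C(C)(C)C)c(O[Si](C)(C)C(C)(C)C)c1)[C@@H](CO[Si](C)(C)C(C)(C)C)O2 | intermediate
18 | (2R,3R)-3-ArC-2-[(TBS-oxy)methyl]-2,3-dihydro-1,4-benzodioxine-6-carbaldehyde (BD–CHO) | O=Cc1ccc2c(c1)O[C@H](c1ccc(O[Si](C)(C)C(C)(C)C)c(O[Si](C)(C)C(C)(C)C)c1)[C@@H](CO[Si](C)(C)C(C)(C)C)O2 | intermediate
19 | 3-bromo-4-hydroxybenzaldehyde | O=Cc1ccc(O)c(Br)c1 | starting material
20 | ethyl (triphenylphosphoranylidene)acetate | CCOC(=O)C=P(c1ccccc1)(c1ccccc1)c1ccccc1 | starting material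
21 | ethyl (E)-3-(3-bromo-4-hydroxyphenyl)prop-2-enoate | CCOC(=O)/C=C/c1ccc(O)c(Br)c1 | intermediate
22 | (R)-4-benzyloxazolidin-2-one | O=C1N[C@H](Cc2ccccc2)CO1 | starting material
23 | chloroacetyl chloride | O=C(Cl)CCl | starting material
24 | lithium salt of (R)-4-benzyloxazolidin-2-one | [Li]N1[C@H](Cc2ccccc2)COC1=O | intermediate (not isolated)
25 | (R)-4-benzyl-3-(chloroacetyl)oxazolidin-2-one | O=C(CCl)N1[C@H](Cc2ccccc2)COC1=O | intermediate
26 | ethyl (E)-3-(4-{2-[(4R)-4-benzyl-2-oxooxazolidin-3-yl]-2-oxoethoxy}-3-bromophenyl)prop-2-enoate | CCOC(=O)/C=C/c1ccc(OCC(=O)N2[C@H](Cc3ccccc3)COC2=O)c(Br)c1 | intermediate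
27 | dibutylboron (Z)-enolate of 26 | CCCCB(CCCC)O/C(=C\Oc1ccc(/C=C/C(=O)OCC)cc1Br)N1[C@H](Cc2ccccc2)COC1=O | intermediate (not isolated)
28 | (4R)-4-benzyl-3-[(2R,3S)-3-(BD)-2-{2-bromo-4-[(E)-3-ethoxy-3-oxoprop-1-en-1-yl]phenoxy}-3-hydroxypropanoyl]oxazolidin-2-one | CCOC(=O)/C=C/c1ccc(O[C@@H](C(=O)N2[C@H](Cc3ccccc3)COC2=O)[C@@H](O)c2ccc3c(c2)O[C@H](c2ccc(O[Si](C)(C)C(C)(C)C)c(O[Si](C)(C)C(C)(C)C)c2)[C@@H](CO[Si](C)(C)C(C)(C)C)O3)c(Br)c1 | intermediate
29 | ethyl (E)-3-(3-bromo-4-{[(1S,2S)-1-(BD)-1,3-dihydroxypropan-2-yl]oxy}phenyl)prop-2-enoate | CCOC(=O)/C=C/c1ccc(O[C@@H](CO)[C@@H](O)c2ccc3c(c2)O[C@H](c2ccc(O[Si](C)(C)C(C)(C)C)c(O[Si](C)(C)C(C)(C)C)c2)[C@@H](CO[Si](C)(C)C(C)(C)C)O3)c(Br)c1 | intermediate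
30 | ethyl (E)-3-(3-bromo-4-{[(1S,2S)-1-(BD)-1-hydroxy-3-(TIPS-oxy)propan-2-yl]oxy}phenyl)prop-2-enoate | CCOC(=O)/C=C/c1ccc(O[C@@H](CO[Si](C(C)C)(C(C)C)C(C)C)[C@@H](O)c2ccc3c(c2)O[C@H](c2ccc(O[Si](C)(C)C(C)(C)C)c(O[Si](C)(C)C(C)(C)C)c2)[C@@H](CO[Si](C)(C)C(C)(C)C)O3)c(Br)c1 | intermediate
31 | ethyl (E)-3-[(2S,3S)-3-(BD)-2-[(TIPS-oxy)methyl]-2,3-dihydro-1,4-benzodioxin-6-yl]prop-2-enoate | CCOC(=O)/C=C/c1ccc2c(c1)O[C@@H](c1ccc3c(c1)O[C@H](c1ccc(O[Si](C)(C)C(C)(C)C)c(O[Si](C)(C)C(C)(C)C)c1)[C@@H](CO[Si](C)(C)C(C)(C)C)O3)[C@H](CO[Si](C(C)C)(C(C)C)C(C)C)O2 | intermediate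
32 | (E)-3-[(2S,3S)-3-(BD)-2-[(TIPS-oxy)methyl]-2,3-dihydro-1,4-benzodioxin-6-yl]prop-2-en-1-ol | OC/C=C/c1ccc2c(c1)O[C@@H](c1ccc3c(c1)O[C@H](c1ccc(O[Si](C)(C)C(C)(C)C)c(O[Si](C)(C)C(C)(C)C)c1)[C@@H](CO[Si](C)(C)C(C)(C)C)O3)[C@H](CO[Si](C(C)C)(C(C)C)C(C)C)O2 | intermediate
33 | (E)-3-[(2S,3S)-3-[(2R,3R)-3-(3,4-dihydroxyphenyl)-2-(hydroxymethyl)-2,3-dihydro-1,4-benzodioxin-6-yl]-2-(hydroxymethyl)-2,3-dihydro-1,4-benzodioxin-6-yl]prop-2-en-1-ol | OC/C=C/c1ccc2c(c1)O[C@@H](c1ccc3c(c1)O[C@H](c1ccc(O)c(O)c1)[C@@H](CO)O3)[C@H](CO)O2 | target

## Step count and risk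

Total step count: 22.
Longest linear sequence: 17 steps (steps 1–3, 6–13, 17–22).

Least certain steps:

**Step 10 (key step).** The most likely failure is erosion of the trans preference if ring closure outruns face exchange of the π-allyl complex. The σ-allyl form with palladium on C8' could also expel the C7' aryloxide to give a diene, and intermolecular etherification could compete. Both ligand antipodes (to find the one matched with C7') and high dilution would be tried first. The fallback drops the allyl–palladium chemistry and sets out from 11. Iodoetherification (I2, NaHCO3, MeCN, 0 °C) closes the same ring 6-exo through a chair transition state with the aryl group equatorial, giving the trans (2S,3R)-3-ArC-6-(dimethoxymethyl)-2-(iodomethyl)-2,3-dihydro-1,4-benzodioxine F1. Displacement with CsOAc in DMF gives the [(2R,3R)-3-ArC-6-(dimethoxymethyl)-2,3-dihydro-1,4-benzodioxin-2-yl]methyl acetate F2, and i-Bu2AlH at −78 °C releases alcohol 16, where the route is rejoined.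

**Step 6.** Partial loss of configuration can occur if the oxyphosphonium ion of the electron-rich benzylic propargylic alcohol ionises before the phenol attacks. The fallback makes the C7'–O bond under catalyst control. Alcohol 6 (its configuration no longer matters) is acetylated (Ac2O, Et3N, DMAP) to 1-ArC-prop-2-yn-1-yl acetate F3. A monovalent copper catalyst (CuOTf·1/2C6H6 with a chiral Ph-pybox ligand, i-Pr2NEt) then couples F3 with phenol 8 by enantioselective propargylic etherification through a copper acetylide–allenylidene species, returning to 9.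

**Step 9.** Slow turnover at the hindered alkene, or migration of the double bond into an enol ether by ruthenium hydride species, would lower the yield. The fallback avoids metathesis and sets out from alkyne 10. Double deprotonation with EtMgBr and addition to paraformaldehyde gives (4R)-4-ArC-4-[5-(dimethoxymethyl)-2-hydroxyphenoxy]but-2-yn-1-ol F4. Lindlar semihydrogenation gives the (2Z,4S)-but-2-en-1-ol F5, and methyl chloroformate with pyridine gives the bis(methyl carbonate) F6. One equivalent of pyrrolidine at 0 °C removes the more electrophilic aryl carbonate to give the (2Z,4S) isomer of 13, F7. Under the conditions of step 10, F7 enters the same π-allyl manifold and returns to the route at 14.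

**Step 11.** Over-oxidation of the electron-rich arenes by ozone, or epimerisation and β-aryloxide loss at the α-aryloxy aldehyde before reduction, are the likely problems. The fallback sets out from 14 and separates the events. Dihydroxylation (OsO4 cat., N-methylmorpholine N-oxide, acetone/H2O) gives 1-[(2R,3R)-3-ArC-6-(dimethoxymethyl)-2,3-dihydro-1,4-benzodioxin-2-yl]ethane-1,2-diol F8. Buffered NaIO4 cleaves F8 to aldehyde 15, which is reduced at once with NaBH4 to 16.

**Step 20.** β-Hydride loss from the palladium alkoxide (giving the aryl ketone and the debrominated arene) or base-induced silyl migration would divert the material. The fallback sets out from 30 and closes the ring from the other polarity. Miyaura borylation (bis(pinacolato)diboron, Pd(dppf)Cl2, KOAc, dioxane, 80 °C) gives the pinacol arylboronate F9, and H2O2 with NaHCO3 gives the phenol F10. Catalytic camphorsulfonic acid in CH2Cl2 at 0 °C ionises the benzylic alcohol, which ring B stabilises through its para oxygen, and the phenol closes to the thermodynamically preferred trans ring under control of C8, returning to 31.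

## Further compounds

F1 | step 10 | (2S,3R)-3-ArC-6-(dimethoxymethyl)-2-(iodomethyl)-2,3-dihydro-1,4-benzodioxine (trans) | COC(OC)c1ccc2c(c1)O[C@H](c1ccc(O[Si](C)(C)C(C)(C)C)c(O[Si](C)(C)C(C)(C)C)c1)[C@@H](CI)O2
F2 | step 10 | [(2R,3R)-3-ArC-6-(dimethoxymethyl)-2,3-dihydro-1,4-benzodioxin-2-yl]methyl acetate | COC(OC)c1ccc2c(c1)O[C@H](c1ccc(O[Si](C)(C)C(C)(C)C)c(O[Si](C)(C)C(C)(C)C)c1)[C@@H](COC(C)=O)O2
F3 | step 6 | (R)-1-ArC-prop-2-yn-1-yl acetate (configuration irrelevant) | CC(=O)O[C@@H](c1ccc(O[Si](C)(C)C(C)(C)C)c(O[Si](C)(C)C(C)(C)C)c1)C#C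
F4 | step 9 | (4R)-4-ArC-4-[5-(dimethoxymethyl)-2-hydroxyphenoxy]but-2-yn-1-ol | COC(OC)c1ccc(O)c(O[C@H](c2ccc(O[Si](C)(C)C(C)(C)C)c(O[Si](C)(C)C(C)(C)C)c2)C#CCO)c1
F5 | step 9 | (2Z,4S)-4-ArC-4-[5-(dimethoxymethyl)-2-hydroxyphenoxy]but-2-en-1-ol | COC(OC)c1ccc(O)c(O[C@H](c2ccc(O[Si](C)(C)C(C)(C)C)c(O[Si](C)(C)C(C)(C)C)c2)/C=C\CO)c1
F6 | step 9 | (2Z,4S)-4-ArC-4-[5-(dimethoxymethyl)-2-(methoxycarbonyloxy)phenoxy]but-2-en-1-yl methyl carbonate | COC(OC)c1ccc(OC(=O)OC)c(O[C@H](c2ccc(O[Si](C)(C)C(C)(C)C)c(O[Si](C)(C)C(C)(C)C)c2)/C=C\COC(=O)OC)c1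
F7 | step 9 | (2Z,4S)-4-ArC-4-[5-(dimethoxymethyl)-2-hydroxyphenoxy]but-2-en-1-yl methyl carbonate | COC(OC)c1ccc(O)c(O[C@H](c2ccc(O[Si](C)(C)C(C)(C)C)c(O[Si](C)(C)C(C)(C)C)c2)/C=C\COC(=O)OC)c1
F8 | step 11 | 1-[(2R,3R)-3-ArC-6-(dimethoxymethyl)-2,3-dihydro-1,4-benzodioxin-2-yl]ethane-1,2-diol (both carbinol epimers) | COC(OC)c1ccc2c(c1)O[C@H](c1ccc(O[Si](C)(C)C(C)(C)C)c(O[Si](C)(C)C(C)(C)C)c1)[C@@H](C(O)CO)O2
F9 | step 20 | pinacol arylboronate of 30 (Br replaced by 4,4,5,5-tetramethyl-1,3,2-dioxaborolan-2-yl) | CCOC(=O)/C=C/c1ccc(O[C@@H](CO[Si](C(C)C)(C(C)C)C(C)C)[C@@H](O)c2ccc3c(c2)O[C@H](c2ccc(O[Si](C)(C)C(C)(C)C)c(O[Si](C)(C)C(C)(C)C)c2)[C@@H](CO[Si](C)(C)C(C)(C)C)O3)c(B2OC(C)(C)C(C)(C)O2)c1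
F10 | step 20 | phenol of 30 (Br replaced by OH) | CCOC(=O)/C=C/c1ccc(O[C@@H](CO[Si](C(C)C)(C(C)C)C(C)C)[C@@H](O)c2ccc3c(c2)O[C@H](c2ccc(O[Si](C)(C)C(C)(C)C)c(O[Si](C)(C)C(C)(C)C)c2)[C@@H](CO[Si](C)(C)C(C)(C)C)O3)c(O)c1
A1 | alternative 1 | methyl (2R,3R)-2-[(TBS-oxy)methyl]-3-[4-hydroxy-3-(methoxymethoxy)phenyl]-2,3-dihydro-1,4-benzodioxine-6-carboxylate | COC(=O)c1ccc2c(c1)O[C@H](c1ccc(O)c(OCOC)c1)[C@@H](CO[Si](C)(C)C(C)(C)C)O2
A2 | alternative 1 | methyl 3-hydroxy-4-{[(2S)-1-(TBS-oxy)-3-[4-hydroxy-3-(methoxymethoxy)phenyl]propan-2-yl]oxy}benzoate | COC(=O)c1ccc(O[C@H](CO[Si](C)(C)C(C)(C)C)Cc2ccc(O)c(OCOC)c2)c(O)c1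
A3 | alternative 2 | trans-fused dioxane on the methyl shikimate ring carrying BD at C7 and CH2O-TBS at C8 | COC(=O)C1=C[C@@H](O)[C@@H]2[C@@H](C1)O[C@@H](c3ccc4c(c3)O[C@H](c3ccc(O[Si](C)(C)C(C)(C)C)c(O[Si](C)(C)C(C)(C)C)c3)[C@@H](CO[Si](C)(C)C(C)(C)C)O4)[C@H](CO[Si](C)(C)C(C)(C)C)O2
A4 | alternative 2 | methyl 5-O-[(1S)-1-(BD)-2-oxo-3-(TBS-oxy)propyl]shikimate (hydroxy ketone) | COC(=O)C1=C[C@@H](O)[C@@H](O)[C@@H](C1)O[C@@H](c2ccc3c(c2)O[C@H](c2ccc(O[Si](C)(C)C(C)(C)C)c(O[Si](C)(C)C(C)(C)C)c2)[C@@H](CO[Si](C)(C)C(C)(C)C)O3)C(=O)CO[Si](C)(C)C(C)(C)C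
A5 | alternative 3 | trans 3-(BD)-7-bromo-2,3-dihydro-1,4-benzodioxine-2-carbaldehyde (inner dioxane C9 aldehyde, ring A bromide) | Brc1ccc2c(c1)O[C@@H](c1ccc3c(c1)O[C@H](c1ccc(O[Si](C)(C)C(C)(C)C)c(O[Si](C)(C)C(C)(C)C)c1)[C@@H](CO[Si](C)(C)C(C)(C)C)O3)[C@H](C=O)O2
A6 | alternative 3 | (Z)-3-(BD)-2-(4-bromo-2-hydroxyphenoxy)prop-2-enal | O=C/C(Oc1ccc(Br)cc1O)=C/c1ccc2c(c1)O[C@H](c1ccc(O[Si](C)(C)C(C)(C)C)c(O[Si](C)(C)C(C)(C)C)c1)[C@@H](CO[Si](C)(C)C(C)(C)C)O2
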